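**Retrosynthetic overview**

1. Ring A (C1 CO2Me, C2 H, C3 OH, C4 Cl, C5 OMe, C6 O–ring B) is a hydroquinone mono-aryl ether. Its contiguous carbons C6(O-aryl)–C5(OMe)–C4(Cl)–C3(OH) are the four carbons of a 2-aryloxy-3-methoxy-4-chlorofuran, whose ring oxygen ends as the C3 hydroxyl.
2. Last disconnection: the tert-butyl ester and methoxymethyl ether on ring B (13 → 14).
3. Key disconnection: C6–C1 and C3–C2 of ring A, from furan 10 and methyl propiolate by Diels–Alder addition and opening of the oxygen bridge. Ring B is bought; ring A is the only ring built and is formed last.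
4. Furan 10 comes from butenolide 7 (lactone C=O turned into CH by reductive acetylation and loss of acetic acid). Lactone 7 comes from mucochloric acid: its acetal carbon C5 takes the ring B phenol, so the diaryl ether C–O bond is made as an acetal bond; C4–Cl is exchanged for OMe and C3–Cl is kept.
5. Phenol 3 comes from 2,6-dihydroxy-4-methylbenzoic acid by tert-butyl esterification and mono-MOM protection.

Key step: step 8

Remark on the chemistry: the target has no stereocentre. Compounds 5, 6, 7 and 12 are racemic, and 8 and 9 are cis/trans mixtures; this is of no consequence because every stereocentre is lost when the furan and then ring A become aromatic.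

**Route**

Step 1
Reactants: 1 2,6-dihydroxy-4-methylbenzoic acid
Product: 2 tert-butyl 2,6-dihydroxy-4-methylbenzoate
Conditions: t-BuOC(=NH)CCl3 (2.5 equiv), THF/cyclohexane, rt
Reagents that add atoms: tert-butyl 2,2,2-trichloroacetimidate, CC(C)(C)OC(=N)C(Cl)(Cl)Cl
Why: Imidate esterification: the strongly acidic 2,6-dihydroxybenzoic acid protonates the trichloroacetimidate and takes up the tert-butyl cation at room temperature, without the heating that would decarboxylate it, and the hydrogen-bonded phenols are not alkylated in the absence of a Lewis acid.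

Step 2
Reactants: 2 tert-butyl 2,6-dihydroxy-4-methylbenzoate
Product: 3 tert-butyl 2-hydroxy-6-(methoxymethoxy)-4-methylbenzoate
Conditions: MOMCl (1.05 equiv), i-Pr2NEt, CH2Cl2, 0 °C
Reagents that add atoms: chloromethyl methyl ether, COCCl
Why: Williamson-type O-alkylation of a symmetrical diol, in which the hydroxyl left after the first etherification is held in a strong hydrogen bond to the ester carbonyl and should react more slowly, so that the mono-ether can be separated from unreacted 2 and bis-ether.

Step 3
Reactants: 4 mucochloric acid (3,4-dichloro-5-hydroxyfuran-2(5H)-one)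
Product: 5 3,4-dichloro-5-oxo-2,5-dihydrofuran-2-yl methyl carbonate (racemic)
Conditions: ClCO2Me, i-Pr2NEt, CH2Cl2, 0 °C
Reagents that add atoms: methyl chloroformate, COC(=O)Cl
Why: O-acylation of the lactol hydroxyl of the cyclic pseudo-acid form with a chloroformate gives the mixed carbonate and so turns the hemiacetal hydroxyl into a leaving group.

Step 4
Reactants: 3 tert-butyl 2-hydroxy-6-(methoxymethoxy)-4-methylbenzoate; 5 3,4-dichloro-5-oxo-2,5-dihydrofuran-2-yl methyl carbonate
Product: 6 tert-butyl 2-[(3,4-dichloro-5-oxo-2,5-dihydrofuran-2-yl)oxy]-6-(methoxymethoxy)-4-methylbenzoate (racemic)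
Conditions: CsF (2 equiv), CH2Cl2, rt
Reagents that add atoms: none
Why: Nucleophilic substitution at the acylal carbon C5 of the butenolide: the phenoxide of 3 displaces the methyl carbonate, which breaks down to CO2 and methanol, a palladium-free gamma-etherification of mucohalic carbonates by phenols that should prefer C5 over the vinylic chloride at C4 under a mild fluoride base.

Step 5
Reactants: 6 tert-butyl 2-[(3,4-dichloro-5-oxo-2,5-dihydrofuran-2-yl)oxy]-6-(methoxymethoxy)-4-methylbenzoate
Product: 7 tert-butyl 2-[(4-chloro-3-methoxy-5-oxo-2,5-dihydrofuran-2-yl)oxy]-6-(methoxymethoxy)-4-methylbenzoate (racemic)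
Conditions: NaOMe (1.05 equiv), MeOH/THF, −30 → 0 °C
Reagents that add atoms: sodium methoxide, C[O-].[Na+]
Why: Vinylic nucleophilic substitution by addition–elimination: methoxide adds to the beta carbon of the vinylogous acid chloride (the carbon next to the acetal carbon) and the lactone enolate expels chloride, whereas the alpha chlorine cannot leave in this way and stays.

Step 6
Reactants: 7 tert-butyl 2-[(4-chloro-3-methoxy-5-oxo-2,5-dihydrofuran-2-yl)oxy]-6-(methoxymethoxy)-4-methylbenzoate
Product: 9 tert-butyl 2-{[5-(acetyloxy)-4-chloro-3-methoxy-2,5-dihydrofuran-2-yl]oxy}-6-(methoxymethoxy)-4-methylbenzoate, via diisobutylaluminium lactolate 8 (not isolated)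
Conditions: i-Bu2AlH (1.2 equiv), CH2Cl2, −78 °C; then pyridine, DMAP, Ac2O, −78 → 0 °C
Reagents that add atoms: acetic anhydride, CC(=O)OC(C)=O
Why: Reductive acetylation of a lactone: 1,2-addition of hydride gives a tetrahedral aluminium hemiacetal that is stable at −78 °C and is acetylated in the same flask, so that the free lactol, which could ring-open and lose the ring B phenol, is never set free, while the doubly ortho-substituted tert-butyl benzoate is too hindered to be reduced.

Step 7
Reactants: 9 tert-butyl 2-{[5-(acetyloxy)-4-chloro-3-methoxy-2,5-dihydrofuran-2-yl]oxy}-6-(methoxymethoxy)-4-methylbenzoate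
Product: 10 tert-butyl 2-[(4-chloro-3-methoxyfuran-2-yl)oxy]-6-(methoxymethoxy)-4-methylbenzoate
Conditions: Me3SiOTf (1.2 equiv), i-Pr2NEt (3 equiv), CH2Cl2, −78 → −20 °C; aq. NaHCO3
Reagents that add atoms: none
Why: Ionisation–deprotonation (1,4-elimination of acetic acid): the silyl triflate ionises the acetal acetate to an oxocarbenium ion stabilised through the neighbouring methoxy enol ether, and the amine removes the proton from the aryloxy-bearing carbon, aromatising the 2,5-dihydrofuran in the same way as the classical preparations of 2-acetoxyfuran and 2-methoxyfuran from 2,5-disubstituted 2,5-dihydrofurans.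

Step 8
Reactants: 10 tert-butyl 2-[(4-chloro-3-methoxyfuran-2-yl)oxy]-6-(methoxymethoxy)-4-methylbenzoate; 11 methyl propiolate
Product: 13 tert-butyl 2-[3-chloro-4-hydroxy-2-methoxy-6-(methoxycarbonyl)phenoxy]-6-(methoxymethoxy)-4-methylbenzoate, via oxanorbornadiene cycloadduct 12 (not isolated)
Conditions: methyl propiolate (5 equiv), toluene, 80 °C; then PPTS (10 mol%), CH2Cl2, rt
Reagents that add atoms: none
Why: The electron-rich furan 10 (diene) and methyl propiolate (dienophile) should combine in an asynchronous normal-demand (4+2) cycloaddition in which the unsubstituted furan C5 bonds first to the propiolate CH and the aryloxy-bearing C2 then bonds to the ester-bearing carbon, giving 7-oxanorbornadiene 12. The closest known reaction type is the Diels–Alder addition of 2-alkoxy- and 2-silyloxyfurans to acetylenic esters, followed in the same flask by opening of the oxygen bridge to para-alkoxyphenols. Ring A is closed by this intermolecular cycloaddition, which forms C6–C1 and C3–C2 in one operation as the six-membered carbon frame of the bicycle; heterolysis of the bridge C–O bond at the aryloxy-bearing bridgehead and loss of the proton from the other bridgehead then aromatise it, the bridge oxygen becoming the C3 hydroxyl. No stereocentre remains in 13, the two bridgehead centres of racemic 12 being destroyed on aromatisation. The step needs regioselectivity in the cycloaddition, which should be secured by donation from the 2-aryloxy oxygen toward C5, by the 4-chlorine raising the coefficient at the adjacent terminus, by the absence of a substituent at C5, and by the 3-methoxy group being twisted out of conjugation between its two neighbours; the direction of bridge opening is secured because only the CH bridgehead can lose a proton and the aryloxy group stabilises the cation at the other.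

Step 9
Reactants: 13 tert-butyl 2-[3-chloro-4-hydroxy-2-methoxy-6-(methoxycarbonyl)phenoxy]-6-(methoxymethoxy)-4-methylbenzoate
Product: 14 2-[3-chloro-4-hydroxy-2-methoxy-6-(methoxycarbonyl)phenoxy]-6-hydroxy-4-methylbenzoic acid (target)
Conditions: TFA/CH2Cl2 (1:3), H2O (5 equiv), 0 °C → rt
Reagents that add atoms: none
Why: Acidolysis: the tert-butyl ester ionises to the tert-butyl cation, lost as isobutene, and the methoxymethyl acetal is hydrolysed, while the methyl ester, the aryl chloride and the diaryl ether are inert to TFA at room temperature.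

**Compound list**

1 | 2,6-dihydroxy-4-methylbenzoic acid | Cc1cc(O)c(C(=O)O)c(O)c1 | starting material
2 | tert-butyl 2,6-dihydroxy-4-methylbenzoate | Cc1cc(O)c(C(=O)OC(C)(C)C)c(O)c1 | intermediate
3 | tert-butyl 2-hydroxy-6-(methoxymethoxy)-4-methylbenzoate | COCOc1cc(C)cc(O)c1C(=O)OC(C)(C)C | intermediate
4 | mucochloric acid (3,4-dichloro-5-hydroxyfuran-2(5H)-one) | O=C1OC(O)C(Cl)=C1Cl | starting material
5 | 3,4-dichloro-5-oxo-2,5-dihydrofuran-2-yl methyl carbonate (racemic) | COC(=O)OC1OC(=O)C(Cl)=C1Cl | intermediate
6 | tert-butyl 2-[(3,4-dichloro-5-oxo-2,5-dihydrofuran-2-yl)oxy]-6-(methoxymethoxy)-4-methylbenzoate (racemic) | COCOc1cc(C)cc(OC2OC(=O)C(Cl)=C2Cl)c1C(=O)OC(C)(C)C | intermediate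
7 | tert-butyl 2-[(4-chloro-3-methoxy-5-oxo-2,5-dihydrofuran-2-yl)oxy]-6-(methoxymethoxy)-4-methylbenzoate (racemic) | COCOc1cc(C)cc(OC2OC(=O)C(Cl)=C2OC)c1C(=O)OC(C)(C)C | intermediate
8 | tert-butyl 2-({4-chloro-5-[(diisobutylalumanyl)oxy]-3-methoxy-2,5-dihydrofuran-2-yl}oxy)-6-(methoxymethoxy)-4-methylbenzoate (diisobutylaluminium lactolate, cis/trans mixture, not isolated) | COCOc1cc(C)cc(OC2OC(O[Al](CC(C)C)CC(C)C)C(Cl)=C2OC)c1C(=O)OC(C)(C)C | intermediate
9 | tert-butyl 2-{[5-(acetyloxy)-4-chloro-3-methoxy-2,5-dihydrofuran-2-yl]oxy}-6-(methoxymethoxy)-4-methylbenzoate (cis/trans mixture, racemic) | COCOc1cc(C)cc(OC2OC(OC(C)=O)C(Cl)=C2OC)c1C(=O)OC(C)(C)C | intermediate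
10 | tert-butyl 2-[(4-chloro-3-methoxyfuran-2-yl)oxy]-6-(methoxymethoxy)-4-methylbenzoate | COc1c(Cl)coc1Oc1cc(C)cc(OCOC)c1C(=O)OC(C)(C)C | intermediate
11 | methyl propiolate | C#CC(=O)OC | starting material
12 | tert-butyl 2-{[5-chloro-6-methoxy-2-(methoxycarbonyl)-7-oxabicyclo[2.2.1]hepta-2,5-dien-1-yl]oxy}-6-(methoxymethoxy)-4-methylbenzoate (racemic, not isolated) | COC(=O)C1=CC2OC1(Oc1cc(C)cc(OCOC)c1C(=O)OC(C)(C)C)C(OC)=C2Cl | intermediate
13 | tert-butyl 2-[3-chloro-4-hydroxy-2-methoxy-6-(methoxycarbonyl)phenoxy]-6-(methoxymethoxy)-4-methylbenzoate | COC(=O)c1cc(O)c(Cl)c(OC)c1Oc1cc(C)cc(OCOC)c1C(=O)OC(C)(C)C | intermediate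
14 | 2-[3-chloro-4-hydroxy-2-methoxy-6-(methoxycarbonyl)phenoxy]-6-hydroxy-4-methylbenzoic acid | COC(=O)c1cc(O)c(Cl)c(OC)c1Oc1cc(C)cc(O)c1C(=O)O | target

**Step count**

Total steps: 9. Longest linear sequence: 8 steps (from 1 through steps 1, 2, 4, 5, 6, 7, 8 and 9); the mucochloric acid branch joins at step 4 after one step.

**Steps most likely to fail**

Step 8. The cycloaddition may take the reverse orientation if the 3-methoxy group, and not the 2-aryloxy group, decides which furan alpha carbon is the nucleophilic end. The ester would then end up next to the hydroxyl instead of next to the aryloxy group. The fallback sets out from furan 10 and uses a dienophile whose polarity is opposite to that of the propiolate, methyl (E)-3-nitroacrylate F1 (CH2Cl2, −20 °C → rt). In F1 the nitro group makes the ester-bearing carbon the electrophilic end, so that this carbon should bond to the aryloxy-bearing furan carbon. This should give the nitro cycloadduct tert-butyl 2-{[5-chloro-6-methoxy-2-(methoxycarbonyl)-3-nitro-7-oxabicyclo[2.2.1]hept-5-en-1-yl]oxy}-6-(methoxymethoxy)-4-methylbenzoate F2. Treatment with DBU (THF, 0 °C) should remove the proton alpha to the ester and expel nitrite. This returns the route to oxanorbornadiene 12, which opens to 13 as in step 8.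

Step 6. The aluminium hemiacetal may ring-open before it is acetylated and expel the ring B phenoxide, or hydride addition to the vinylogous carbonate carbonyl may be so slow that other sites are attacked. The fallback sets out from lactone 7 and avoids hydride. Deprotonation at the acetal carbon (KN(SiMe3)2, THF, −78 °C) should give the aromatic furan-2-olate, which is O-sulfonylated with PhNTf2 to the furyl triflate tert-butyl 2-({4-chloro-3-methoxy-5-[(trifluoromethanesulfonyl)oxy]furan-2-yl}oxy)-6-(methoxymethoxy)-4-methylbenzoate F3. Palladium-catalysed formate reduction of the C–OTf bond (Pd(OAc)2, PPh3, HCO2H, Et3N, DMF, 60 °C; the furyl chloride is expected to be inert) should then give furan 10. Compounds 8 and 9 and step 7 are bypassed, and the route is rejoined at 10.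

Step 5. Methoxide may attack the lactone carbonyl of the pseudo-ester instead of C4, which would open the ring and release the ring B phenoxide from the acetal carbon. The fallback sets out from phenol 3 and carries the methoxy group from the start. Commercial 4-methoxyfuran-2(5H)-one F4 is chlorinated at the nucleophilic alpha carbon (NCS, MeCN, 50 °C) to 3-chloro-4-methoxyfuran-2(5H)-one F5. Radical bromination at the gamma position (NBS, AIBN, PhCF3, reflux) should give 5-bromo-3-chloro-4-methoxyfuran-2(5H)-one F6. Phenol 3 then displaces the reactive acylal bromide (K2CO3, MeCN, 0 °C → rt) to give lactone 7. Compounds 4, 5 and 6 are bypassed, and the route is rejoined at 7.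

**Further compounds**

F1 | step 8 | methyl (E)-3-nitroacrylate (reagent, bought or freshly prepared) | COC(=O)/C=C/[N+](=O)[O-]
F2 | step 8 | tert-butyl 2-{[5-chloro-6-methoxy-2-(methoxycarbonyl)-3-nitro-7-oxabicyclo[2.2.1]hept-5-en-1-yl]oxy}-6-(methoxymethoxy)-4-methylbenzoate (racemic, ester and nitro trans, endo/exo mixture, no configuration assigned) | COC(=O)C1C([N+](=O)[O-])C2OC1(Oc1cc(C)cc(OCOC)c1C(=O)OC(C)(C)C)C(OC)=C2Cl
F3 | step 6 | tert-butyl 2-({4-chloro-3-methoxy-5-[(trifluoromethanesulfonyl)oxy]furan-2-yl}oxy)-6-(methoxymethoxy)-4-methylbenzoate | COCOc1cc(C)cc(Oc2oc(OS(=O)(=O)C(F)(F)F)c(Cl)c2OC)c1C(=O)OC(C)(C)C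
F4 | step 5 | 4-methoxyfuran-2(5H)-one (bought) | COC1=CC(=O)OC1
F5 | step 5 | 3-chloro-4-methoxyfuran-2(5H)-one | COC1=C(Cl)C(=O)OC1
F6 | step 5 | 5-bromo-3-chloro-4-methoxyfuran-2(5H)-one (racemic) | COC1=C(Cl)C(=O)OC1Br
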